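- You want to know, for this flask at 50% conversion, how the rate of making product answers to more spent carrier and to more salt in the second phase.

the same everywhere: substrate 0.050 M; spent carrier 3.5 mM
- delta: salt in the second phase 0.055 M; impurity 0.20 mM; run made earlier
- epsilon: salt in the second phase 0.055 M; impurity 0.30 mM; run made earlier
- flask: salt in the second phase 0.0550 M; impurity 0.40 mM; volume of the second phase over the first 2.0

- delta (time / h: product / %, substrate / %): 0.500: 7.6, 92.1; 1.00: 15.3, 85.6; 2.00: 27.2, 72.3; 4.00: 43.9, 56.2; 8.00: 61.7, 38.4
- epsilon (time / h: product / %, substrate / %): 0.667: 10.3, 89.6; 2.00: 26.9, 73.5; 3.00: 35.7, 64.1; 5.00: 49.1, 50.9; 8.00: 61.6, 38.8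

(standard deviation of a reading: 0.5 percentage points)

- in the second phase: salt in the second phase, spent salt in the second phase; everything else is in the first
- charges count per volume of the first phase; a concentration in a rate is the amount of a species over the volume of its own phase; every rate counts per litre of the first phase
- the numbers in the tables scatter by 0.5 percentage points (one standard deviation)
- on the list of suspects stand: spent carrier + salt in the second phase <-> fresh carrier + spent salt in the second phase; substrate + fresh carrier -> product + spent carrier; fresh carrier <-> dormant form; fresh carrier + impurity -> spent catalyst
- the earlier runs hold the two phases in the same ratio of volumes as the flask asked about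
- no earlier run changes the charge of spent carrier; that part of a forecast is a guess
- no earlier run changes the charge of salt in the second phase; that part of a forecast is a guess

- apparent order in spent carrier when 50% of the substrate are converted (percent change of the rate of making product for one percent more spent carrier charged)
- apparent order in salt in the second phase when 50% of the substrate are converted (percent change of the rate of making product for one percent more salt in the second phase charged)

- The delta run's first-order constant for substrate loss reads 0.155 h⁻¹ in the first 1.00 h and 0.0952 h⁻¹ between 4.00 h and 8.00 h, so the main step with a constant catalyst does not describe these readings.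
- Take the main step first, substrate + fresh carrier → product + spent carrier, with the carrier held fresh: the order is one in carrier and 0 in salt.
- Add the exchange with salt: the share of fresh carrier now depends on salt, so the salt order lies between 0 and one, while the carrier order stays one. Substrate is the limiting reagent, at 0.050 M against 0.0550 M of salt.
- Add the impurity: if it takes a fixed amount I of fresh carrier from a charge Q, the rate follows Q − I. Define the poison share φ = I/Q, the fraction of the carrier charge that the impurity can remove, here 11.4%.
- The carrier order then becomes 1/(1 − φ), which is 1.13.
- Add the dormant form last: I take it as a fixed share of the working carrier, and a fixed share leaves that order unchanged. On that assumption my reckoning commits to 1.13 for carrier.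
- The forecast gives 1.05 (0.9 to 1.2) for carrier, below my figure, and 0.7 (0.4 to 1.05) for salt, and it says: “Delta and epsilon barely differ, so impurity has little visible effect”.
- The flask gives 1.5 for carrier, above my figure by 0.370, and 0.39 for salt, below the forecast's value.

    spent carrier + salt in the second phase ⇌ fresh carrier + spent salt in the second phase (K = 5.43, k = 24.5 M⁻¹ min⁻¹)
    substrate + fresh carrier → product + spent carrier (k = 1.01 M⁻¹ min⁻¹)
    fresh carrier ⇌ dormant form (K = 1.53, k = 0.00190 min⁻¹)
    fresh carrier + impurity → spent catalyst (k = 11500 M⁻¹ min⁻¹)

- In this flask, by 1.20 h impurity stood at 0% of its charge and spent catalyst at 11.4% of the catalyst charged, where φ was 11.4%. From then to 6.00 h the main step took substrate from 82.9% to 47.3%, while fresh carrier went from 69.9% to 44.2% and dormant form rose from 9.64% to 31.7%. The delta run has φ of 5.71%, so the carrier share that its impurity leaves is 1.06 times this flask's, and its product reading, interpolated between 1.00 h and 2.00 h to 1.20 h, is 1.03 times this flask's 17.1%.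

(All runs come from a simulation on assumed constants; scatter was added.)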